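Everything rests on cutting the benzylic ether bond O1–C2 of the oxolane. Because C2 carries the electron-rich 3,4-dimethoxyphenyl ring and C3 carries the C6 hydroxymethyl arm, C2–C3 can be an aryl oxirane that the C5 hydroxyl opens at C2. In one operation this 5-endo opening closes the oxolane, sets C2 by inversion and leaves the oxirane oxygen on C3 as a tertiary alcohol that is later removed by a radical reduction which also sets C3. The precursor is a trisubstituted epoxy diol: aryl cis to a 1-silyloxy-2-hydroxyethyl arm (C4, C5), hydroxymethyl (C6) on the same oxirane carbon, assembled from (S)-3-hydroxy-γ-butyrolactone and veratraldehyde.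

Key step: step 6

Remark on labels: O1, C2 (aryl-bearing), C3, C4 (oxygen-bearing) and C5 are the oxolane atoms of the target and C6 is the CH2 on C3; the same labels are used for the open-chain intermediates. The spatial arrangement at C4 is that of lactone 1 throughout; CIP letters at C3 and C4 change along the route only where neighbour priorities change.

Assumption: the L-fructose-derived enantiomer of the Shi ketone is taken as an available catalyst (mirror image of the common D-fructose-derived ketone, made from L-sorbose).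

Step 1
Reactants: 1 (S)-3-hydroxy-γ-butyrolactone
Product: 2 (4S)-4-[(tert-butyldimethylsilyl)oxy]oxolan-2-one
Conditions: TBSCl, imidazole, DMF, rt
Reagents that add atoms: tert-butyldimethylsilyl chloride, CC(C)(C)[Si](C)(C)Cl
Why: Imidazole-promoted silylation of a secondary alcohol masks the hydroxyl before enolate chemistry and leaves the stereocentre untouched.

Step 2
Reactants: 2 (4S)-4-[(tert-butyldimethylsilyl)oxy]oxolan-2-one; 3 veratraldehyde
Product: 4 (3S,4S)-4-[(tert-butyldimethylsilyl)oxy]-3-[(3,4-dimethoxyphenyl)(hydroxy)methyl]oxolan-2-one (3,4-trans; carbinol centre as a mixture)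
Conditions: LiN(SiMe3)2 (1.1 equiv), THF, −78 °C; 3, −78 °C; aq. NH4Cl quench at −78 °C
Reagents that add atoms: none
Why: Lithium enolate aldol addition, in which a β-silyloxy γ-lactone enolate (the class used with silylated 2-deoxyribonolactones) should hold at −78 °C without β-elimination and add to the aldehyde anti to the silyloxy group, the two new centres being erased in step 3.

Step 3
Reactants: 4 (3S,4S)-4-[(tert-butyldimethylsilyl)oxy]-3-[(3,4-dimethoxyphenyl)(hydroxy)methyl]oxolan-2-one
Product: 6 (3E,4S)-4-[(tert-butyldimethylsilyl)oxy]-3-[(3,4-dimethoxyphenyl)methylidene]oxolan-2-one, via benzylic mesylate 5 (not isolated)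
Conditions: MsCl, Et3N, CH2Cl2, 0 °C; then DBU, 0 °C to rt
Reagents that add atoms: methanesulfonyl chloride, CS(=O)(=O)Cl (its atoms stay only in intermediate 5)
Why: Mesylation then E1cB elimination (aldol condensation by dehydration) expels the benzylic mesylate, a far better leaving group than the ring silyloxide, and should give the conjugated E-arylidene lactone (aryl anti to the carbonyl, syn to C4) as in related α-arylidene butyrolactones.

Step 4
Reactants: 6 (3E,4S)-4-[(tert-butyldimethylsilyl)oxy]-3-[(3,4-dimethoxyphenyl)methylidene]oxolan-2-one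
Product: 7 (2S,3Z)-2-[(tert-butyldimethylsilyl)oxy]-3-[(3,4-dimethoxyphenyl)methylidene]butane-1,4-diol
Conditions: i-Bu2AlH (4 equiv), CH2Cl2, −78 to 0 °C; aq. KNaC4H4O6 work-up
Reagents that add atoms: none
Why: i-Bu2AlH reduction of an α,β-unsaturated lactone proceeds by 1,2-hydride delivery through the lactol to the allylic 1,4-diol without touching the alkene, so the olefin geometry (now Z by CIP, aryl cis to C4) and C4 are kept.

Step 5
Reactants: 7 (2S,3Z)-2-[(tert-butyldimethylsilyl)oxy]-3-[(3,4-dimethoxyphenyl)methylidene]butane-1,4-diol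
Product: 8 (2R)-2-[(tert-butyldimethylsilyl)oxy]-2-[(2S,3S)-3-(3,4-dimethoxyphenyl)-2-(hydroxymethyl)oxiran-2-yl]ethan-1-ol
Conditions: 1,2:4,5-di-O-isopropylidene-β-L-erythro-2,3-hexodiulo-2,6-pyranose (ent-Shi ketone, 30 mol%), KHSO5 (Oxone, 2KHSO5·KHSO4·K2SO4), K2CO3, Bu4NHSO4 (cat.), MeCN–CH2(OMe)2–aq. Na2B4O7 buffer (pH about 10.5), 0 °C; product used crude
Reagents that add atoms: potassium peroxymonosulfate (active salt of Oxone), [K+].[O-]S(=O)(=O)OO
Why: Shi asymmetric epoxidation (chiral dioxirane, spiro transition state) suits a trisubstituted styrenyl allylic alcohol, tolerates the free diol and spares the acid-labile aryl oxirane in basic buffer, and the L-fructose-derived ketone should deliver oxygen to the face that is also favoured by the substrate (anti to the silyloxy group in the A(1,3)-minimised conformer), giving the (2S,3S)-oxirane with aryl cis to the C4 arm.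

Step 6
Reactants: 8 (2R)-2-[(tert-butyldimethylsilyl)oxy]-2-[(2S,3S)-3-(3,4-dimethoxyphenyl)-2-(hydroxymethyl)oxiran-2-yl]ethan-1-ol
Product: 9 (2R,3S,4R)-4-[(tert-butyldimethylsilyl)oxy]-2-(3,4-dimethoxyphenyl)-3-(hydroxymethyl)oxolan-3-ol
Conditions: (±)-camphor-10-sulfonic acid (5 mol%), CH2Cl2, −40 to −20 °C; Et3N quench
Reagents that add atoms: none
Why: Protonation of the oxirane oxygen by the sulfonic acid weakens the benzylic C2–O bond and the C5 hydroxyl attacks C2 from the rear in a borderline SN2 opening. The closest known reaction type is the acid-catalysed endo-selective cyclisation of aryl- and vinyl-substituted epoxy alcohols to 2-substituted 3-hydroxy cyclic ethers. The oxolane closes in the 5-endo-tet mode, preferred over 4-exo attack at the fully substituted C3 and over oxetane formation by the C6 hydroxyl because only C2 can carry positive charge, stabilised by the 3,4-dimethoxyphenyl ring. The one new stereocentre, C2, is set by inversion of the (3S)-oxirane carbon, which places the aryl group cis to the C4 silyloxy group and to the C3 hydroxyl, while C3 and C4 are untouched. The step needs stereospecific inversion and not a free benzylic cation, and the tethered nucleophile held at the rear of C2, the non-polar solvent, the catalytic weak acid and the low temperature should secure this.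

Step 7
Reactants: 9 (2R,3S,4R)-4-[(tert-butyldimethylsilyl)oxy]-2-(3,4-dimethoxyphenyl)-3-(hydroxymethyl)oxolan-3-ol; 10 3,4-dimethoxybenzoyl chloride
Product: 11 [(2R,3S,4R)-4-[(tert-butyldimethylsilyl)oxy]-2-(3,4-dimethoxyphenyl)-3-hydroxyoxolan-3-yl]methyl 3,4-dimethoxybenzoate
Conditions: pyridine, 4-(dimethylamino)pyridine (cat.), CH2Cl2, 0 °C
Reagents that add atoms: none
Why: Nucleophilic acyl substitution (DMAP-catalysed aroylation) should be selective for the primary C6 hydroxyl because the tertiary C3 hydroxyl is too hindered to react with an aroyl chloride at 0 °C.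

Step 8
Reactants: 11 [(2R,3S,4R)-4-[(tert-butyldimethylsilyl)oxy]-2-(3,4-dimethoxyphenyl)-3-hydroxyoxolan-3-yl]methyl 3,4-dimethoxybenzoate
Product: 12 methyl [(2R,3S,4R)-4-[(tert-butyldimethylsilyl)oxy]-3-{[(3,4-dimethoxybenzoyl)oxy]methyl}-2-(3,4-dimethoxyphenyl)oxolan-3-yl] oxalate
Conditions: ClC(O)CO2Me, 4-(dimethylamino)pyridine (3 equiv), CH2Cl2, 0 °C to rt
Reagents that add atoms: methyl oxalyl chloride, COC(=O)C(=O)Cl
Why: DMAP-activated acylation with the small, highly electrophilic methyl oxalyl chloride is the standard first stage of the Dowd–Choi deoxygenation and has precedent for hindered tertiary hydroxyls on oxolane rings.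

Step 9
Reactants: 12 methyl [(2R,3S,4R)-4-[(tert-butyldimethylsilyl)oxy]-3-{[(3,4-dimethoxybenzoyl)oxy]methyl}-2-(3,4-dimethoxyphenyl)oxolan-3-yl] oxalate
Product: 13 [(2S,3S,4S)-4-[(tert-butyldimethylsilyl)oxy]-2-(3,4-dimethoxyphenyl)oxolan-3-yl]methyl 3,4-dimethoxybenzoate
Conditions: Bu3SnH, 2,2′-azobis(isobutyronitrile) (cat.), toluene, 100 °C
Reagents that add atoms: none
Why: Dowd–Choi radical deoxygenation (a Barton–McCombie variant for tertiary alcohols) fragments the oxalate to the planar tertiary C3 radical, which should take hydrogen from Bu3SnH on the face opposite the cis C2 aryl and C4 silyloxy groups, so the C6 arm ends up cis to both.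

Step 10
Reactants: 13 [(2S,3S,4S)-4-[(tert-butyldimethylsilyl)oxy]-2-(3,4-dimethoxyphenyl)oxolan-3-yl]methyl 3,4-dimethoxybenzoate
Product: 14 [(2S,3R,4S)-2-(3,4-dimethoxyphenyl)-4-hydroxyoxolan-3-yl]methyl 3,4-dimethoxybenzoate
Conditions: HF·pyridine, pyridine, THF, 0 °C to rt
Reagents that add atoms: none
Why: Fluoride-mediated silyl ether cleavage under buffered, non-basic conditions should free the C4 hydroxyl without migration of the neighbouring cis aroyl ester and without touching the benzylic ether.

Compound list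
1 | (S)-3-hydroxy-γ-butyrolactone [(4S)-4-hydroxyoxolan-2-one] | O=C1C[C@H](O)CO1 | starting material
2 | (4S)-4-[(tert-butyldimethylsilyl)oxy]oxolan-2-one | O=C1C[C@H](O[Si](C)(C)C(C)(C)C)CO1 | intermediate
3 | veratraldehyde (3,4-dimethoxybenzaldehyde) | COc1ccc(C=O)cc1OC | starting material
4 | (3S,4S)-4-[(tert-butyldimethylsilyl)oxy]-3-[(3,4-dimethoxyphenyl)(hydroxy)methyl]oxolan-2-one (carbinol centre unassigned, mixture) | O=C1[C@@H](C(O)c2ccc(OC)c(OC)c2)[C@H](O[Si](C)(C)C(C)(C)C)CO1 | intermediate
5 | (3R,4S)-4-[(tert-butyldimethylsilyl)oxy]-3-[(3,4-dimethoxyphenyl)(methanesulfonyloxy)methyl]oxolan-2-one (benzylic mesylate, formed in the flask) | O=C1[C@@H](C(OS(C)(=O)=O)c2ccc(OC)c(OC)c2)[C@H](O[Si](C)(C)C(C)(C)C)CO1 | intermediate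
6 | (3E,4S)-4-[(tert-butyldimethylsilyl)oxy]-3-[(3,4-dimethoxyphenyl)methylidene]oxolan-2-one | O=C1/C(=C/c2ccc(OC)c(OC)c2)[C@H](O[Si](C)(C)C(C)(C)C)CO1 | intermediate
7 | (2S,3Z)-2-[(tert-butyldimethylsilyl)oxy]-3-[(3,4-dimethoxyphenyl)methylidene]butane-1,4-diol | OC/C(=C/c1ccc(OC)c(OC)c1)[C@H](O[Si](C)(C)C(C)(C)C)CO | intermediate
8 | (2R)-2-[(tert-butyldimethylsilyl)oxy]-2-[(2S,3S)-3-(3,4-dimethoxyphenyl)-2-(hydroxymethyl)oxiran-2-yl]ethan-1-ol (aryl cis to the silyloxyethyl arm) | OC[C@@]1(O[C@H]1c1ccc(OC)c(OC)c1)[C@H](O[Si](C)(C)C(C)(C)C)CO | intermediate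
9 | (2R,3S,4R)-4-[(tert-butyldimethylsilyl)oxy]-2-(3,4-dimethoxyphenyl)-3-(hydroxymethyl)oxolan-3-ol (aryl, C3 hydroxyl and silyloxy all cis) | OC[C@@]1(O)[C@H](O[Si](C)(C)C(C)(C)C)CO[C@@H]1c1ccc(OC)c(OC)c1 | intermediate
10 | 3,4-dimethoxybenzoyl chloride | COc1ccc(C(Cl)=O)cc1OC | starting material
11 | [(2R,3S,4R)-4-[(tert-butyldimethylsilyl)oxy]-2-(3,4-dimethoxyphenyl)-3-hydroxyoxolan-3-yl]methyl 3,4-dimethoxybenzoate | COc1ccc(C(=O)OC[C@@]2(O)[C@H](O[Si](C)(C)C(C)(C)C)CO[C@@H]2c2ccc(OC)c(OC)c2)cc1OC | intermediate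
12 | methyl [(2R,3S,4R)-4-[(tert-butyldimethylsilyl)oxy]-3-{[(3,4-dimethoxybenzoyl)oxy]methyl}-2-(3,4-dimethoxyphenyl)oxolan-3-yl] oxalate | COc1ccc(C(=O)OC[C@@]2(OC(=O)C(=O)OC)[C@H](O[Si](C)(C)C(C)(C)C)CO[C@@H]2c2ccc(OC)c(OC)c2)cc1OC | intermediate
13 | [(2S,3S,4S)-4-[(tert-butyldimethylsilyl)oxy]-2-(3,4-dimethoxyphenyl)oxolan-3-yl]methyl 3,4-dimethoxybenzoate (all-cis) | COc1ccc(C(=O)OC[C@@H]2[C@H](O[Si](C)(C)C(C)(C)C)CO[C@@H]2c2ccc(OC)c(OC)c2)cc1OC | intermediate
14 | [(2S,3R,4S)-2-(3,4-dimethoxyphenyl)-4-hydroxyoxolan-3-yl]methyl 3,4-dimethoxybenzoate (all-cis) | COc1ccc(C(=O)OC[C@@H]2[C@H](O)CO[C@@H]2c2ccc(OC)c(OC)c2)cc1OC | target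

Total step count: 10
Longest linear sequence: 10 steps (1 to 14)

Steps most likely to fail

Step 6. The oxirane may ionise to a free benzylic cation before the hydroxyl engages, which would erode the configuration at C2, or a 1,2-shift may compete.

Step 5. The catalyst may not fully control the face on this hindered olefin, or the electron-rich oxirane may open hydrolytically in the aqueous medium. The fallback runs from 7 to 8 by hydroxyl-directed titanium catalysis in an anhydrous medium (Sharpless asymmetric epoxidation): Ti(OiPr)4 (10–20 mol%), L-(+)-diisopropyl tartrate, anhydrous t-BuOOH, 4 Å molecular sieves, CH2Cl2, −25 °C. The C6 allylic hydroxyl binds titanium, and the natural tartrate delivers oxygen to the same face as it does for (E)-2-substituted cinnamyl alcohols. It returns at 8 and makes no compound outside the list (F0). If the titanium alkoxide already triggers ring closure in that flask, the material would arrive as 9 by the same inversion.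

Step 9. Hydrogen-atom transfer to the C3 radical may show poor facial selectivity, and the preceding acylation of the crowded tertiary hydroxyl may be sluggish. The fallback sets C3–H by hydroboration instead, starts from 9 and bypasses steps 7 to 9. NaIO4 in aqueous THF cleaves the 1,2-diol to (2R,4R)-4-[(tert-butyldimethylsilyl)oxy]-2-(3,4-dimethoxyphenyl)oxolan-3-one F1. Non-basic methylenation with Cp2TiMe2 (toluene, 65 °C), chosen to avoid enolisation at C2, gives (2R,4S)-4-[(tert-butyldimethylsilyl)oxy]-2-(3,4-dimethoxyphenyl)-3-methylideneoxolane F2. 9-Borabicyclo[3.3.1]nonane should add from the face opposite the aryl and silyloxy groups, with boron on the terminal carbon. NaBO3 oxidation then gives the all-cis alcohol [(2S,3S,4S)-4-[(tert-butyldimethylsilyl)oxy]-2-(3,4-dimethoxyphenyl)oxolan-3-yl]methanol F3. Aroylation with 10 (pyridine, cat. DMAP) rejoins the route at 13.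

Further compounds
F0 | step 5 | none | none
F1 | step 9 | (2R,4R)-4-[(tert-butyldimethylsilyl)oxy]-2-(3,4-dimethoxyphenyl)oxolan-3-one | O=C1[C@H](O[Si](C)(C)C(C)(C)C)CO[C@@H]1c1ccc(OC)c(OC)c1
F2 | step 9 | (2R,4S)-4-[(tert-butyldimethylsilyl)oxy]-2-(3,4-dimethoxyphenyl)-3-methylideneoxolane | C=C1[C@H](O[Si](C)(C)C(C)(C)C)CO[C@@H]1c1ccc(OC)c(OC)c1
F3 | step 9 | [(2S,3S,4S)-4-[(tert-butyldimethylsilyl)oxy]-2-(3,4-dimethoxyphenyl)oxolan-3-yl]methanol | OC[C@@H]1[C@H](O[Si](C)(C)C(C)(C)C)CO[C@@H]1c1ccc(OC)c(OC)c1
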